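## Analysis of the target

The target (46) is a 6,7-secokaurane of the spirolactone type; with kaurane numbering it is (1S,4R,5R,8S,9S,10S,13R)-configured. Ring A (C1–C5, C10) is a cyclohexane whose quaternary C10 is the spiro atom of a δ-lactone (C7(=O)–O–C20–C10–C9–C8). This lactone is fused through C8–C9 to a bicyclo[3.2.1]octane made of ring C (C8, C9, C11–C14) and ring D (C8, C13–C16), which carries the C15 ketone and the C16=C17 methylene. There are seven stereocentres, three of them quaternary (C4, C8, C10), and C8–C9–C10 form a contiguous, very crowded triad. On ring A the one-carbon arms C19 and C20 are axial and the C1 acetoxy group and the C6 arm are equatorial, all on one face, while C18, H5 and C9 lie on the other; on the bicycle, C10 sits on C9 on the face turned away from the C15–C16 bridge. Sensitive features are the α-methylene cyclopentanone (a Michael acceptor), the exocyclic alkene before the ketone is in place (protonation leads to isomerisation and skeletal shifts), two acetates next to a free primary alcohol (acyl migration), and the lactone, which could migrate to O1 because that ring would also be six-membered. The synthesis is hard because of the congestion at C8–C9–C10 and because four oxygenated carbons on ring A (C1, C6, C19, C20) and two carboxyl-level carbons (C7, C20) must each end in a different state. The strategy rests on the array O–C1–C10–C20: with C20 taken back to an ester, quaternary C10 is the α-carbon of a β-hydroxy ester, an aldol retron inside ring A.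

## Retrosynthetic reasoning

**46 back to 43.** The C15 ketone and the free C6 hydroxyl are unveiled last, through silyl ether 45 and allylic alcohol 44. The enone would not survive the hydride and enolate steps, and allylic oxidation of 43 can only occur at C15 because the other allylic carbon, C13, is a bridgehead.

**43 back to 38.** The acetates come from diol 42. The lactone C7–O20 bond of 41 is cut to give hydroxy tert-butyl ester 38. C7 must stay at the acid level while C20 is reduced, and a tert-butyl ester on quaternary C8 resists hydride. O1 is kept silylated so that only O20 can close, and the ester is cleaved without protic acid because C16=C17 is acid-sensitive.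

**38 back to 36.** The C20 carbinol comes from the methyl ester of 37, which is the silyl ether of the β-hydroxy ester 36. Silylation first excludes retro-aldol opening and fixes the O1/O20 differentiation.

**36 back to 35 (key disconnection).** The C1–C10 bond is cut to the bromo ester aldehyde 35. This removes ring A and two stereocentres (C1, C10) in one step and leaves a precursor whose remaining stereocentres lie on two separable fragments. The forward samarium Reformatsky closure must place C20 axial and O1 equatorial.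

**35 back to 32.** The aldehyde comes from the 4-methoxybenzyl ether through alcohol 34. The bromide of 33 comes from ester 32, in which C10–H is the only enolisable position.

**32 back to 27 and 8.** The C9–C10 bond is cut as a Mukaiyama–Michael addition of ester 27 to bicyclic enone 8; the C12 carbonyl of adduct 30 is then removed. The bicycle steers the nucleophile to the face of C9 opposite the C15–C16 bridge, which is the face required, and the union is convergent.

**8 back to 1 and 3.** The C13–C16 bond is cut to silyl dienol ether 7 of propargyl cyclohexenone 6, which closes by a Conia-ene-type cyclisation. Enone 6 comes by carbonyl transposition from β-keto ester 4, whose quaternary C8 is set by asymmetric alkylation of 2 with 3; 2 comes from 1. C8 is the only stereocentre that needs external control, and C13 follows from it.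

**27 back to 19 and 11.** C10 is inserted by Arndt–Eistert homologation (26 from diazoketone 25 from acid 23), and the C4–C5 bond is cut by an Ireland–Claisen rearrangement of ester 20. The rearrangement sets quaternary C4 and tertiary C5 together by chirality transfer from the carbinol of 19, and the acid partner 11 already carries C6 as a protected alcohol.

**19 back to 12 and 13; 11 back to 9.** The (R)-allylic alcohol 19 comes from aldehyde 12 by Wittig reaction with 13 and protecting-group adjustment (14, 15, 17, 18). Acid 11 comes from diol 9 through 10.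

## Alternatives that were turned down

**Alternative 1: Michael–aldol annulation.** This cuts C8–C9 and C12–C13. A finished ring A would carry a C9=C11–C12 enal on C10 and, esterified to O20, a ring D 1,2-dione ester. Mild base or amine catalysis would add C8 to C9 (closing the lactone) and then C13 to the C12 aldehyde (closing ring C), giving A1. It is more convergent than the chosen route, forms two bonds, two rings and three stereocentres at once, and avoids an intermolecular C9–C10 coupling. On those points it is stronger. Against it: ring A with C1, C4, C5 and quaternary C10 must already exist, which is the problem the aldol closure solves. The Michael step must also discriminate the faces of an acyclic enal on a quaternary carbon with only the tether as control. A1 then needs C12 deoxygenation and regioselective methylenation of one carbonyl of an enolisable 1,2-dione. The chosen route forms fewer bonds in its key step but places the stereochemical risk in a chair-controlled, chelated closure and reaches the C15/C16 functionality by a known allylic oxidation.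

**Alternative 2: ring-contracting Ireland–Claisen.** This cuts C8–C14, taking the C7 carboxyl back to a lactone onto O12 of an allylic C12–C13=C14 unit. The ring-fixed ketene acetal would rearrange through a boat, forming C8–C14 and cleaving O–C12, to give A2 with a 2-bromoallyl arm for later ring D closure. It sets quaternary C8 relative to C9 by chirality transfer rather than by a chiral catalyst, which is more certain than step 2 of the chosen route. Against it: the whole of ring A and the crowded C9–C10 bond must pre-exist. The medium-ring lactone is long to make, the boat must tolerate the ring A substituent on C9, and A2 carries four different oxygen protecting groups that must later be sorted. The chosen route keeps the two halves simple until they are joined and builds ring A on the finished bicycle.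

**Alternative 3: citraconate-tethered Diels–Alder.** This cuts C5–C10 and C3–C4. A 2-silyloxy diene (C10=C1–C2=C3) on C9 of the bicycle would add to a citraconate (C4=C5) tethered through its C6 carboxyl to O20, giving A3 with a cis-fused γ-lactone. It forms two bonds and three stereocentres (C4, C5, C10; two quaternary) in one step, which is clearly better bond economy than the aldol closure. Against it: the diene terminus C10 is fully substituted and carries the bicycle, and the dienophile is trisubstituted, so the cycloaddition is sterically very demanding. Facial selectivity depends on a rotatable C9–C10 bond and on the geometry of the C10=C1 alkene. Afterwards C6 and C19 are both at the carboxyl level and must be reduced while C7 is not, O20 must be moved from C6 to C7, and the C1 ketone must be reduced selectively. The chosen route sets C4 and C5 by a sigmatropic shift on an acyclic fragment, keeps C6 and C19 at the alcohol level throughout, and needs only one reduction (C20).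

Key step: step 23

Remarks on the chemistry:
- Kaurane numbering (C1–C20) is used for all intermediates.
- Compounds 30–35 are carried as C10 epimers because C10 is set only in step 23.
- In step 2 the enantiomer of the phase-transfer catalyst that gives the (1R) ester is used.

## Route

Step 1
Reactants: 1 3-ethoxycyclohex-2-en-1-one
Product: 2 tert-butyl 4-ethoxy-2-oxocyclohex-3-ene-1-carboxylate
Conditions: LiN(iPr)2 (2.1 equiv), THF, −78 °C; Boc2O, −78 → 0 °C; aq. NH4Cl
Reagents that add atoms: di-tert-butyl dicarbonate, CC(C)(C)OC(=O)OC(=O)OC(C)(C)C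
Why: Kinetic deprotonation of the vinylogous ester at the α′ carbon and C-acylation of the enolate; the second equivalent of base turns the product into its enolate and so protects it from further attack.

Step 2
Reactants: 2 tert-butyl 4-ethoxy-2-oxocyclohex-3-ene-1-carboxylate; 3 3-bromoprop-1-yne
Product: 4 tert-butyl (1R)-4-ethoxy-2-oxo-1-(prop-2-yn-1-yl)cyclohex-3-ene-1-carboxylate
Conditions: 3 (1.5 equiv), chiral N-spiro binaphthyl quaternary ammonium bromide with 3,4,5-trifluorophenyl groups at the 3,3′ positions (1 mol%), aq. K2CO3, toluene, 0 °C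
Reagents that add atoms: none
Why: Asymmetric phase-transfer alkylation of a cyclic β-keto tert-butyl ester; the chiral ammonium enolate ion pair exposes one enolate face to the propargylic bromide and sets quaternary C8, from which C13 later follows.

Step 3
Reactants: 4 tert-butyl (1R)-4-ethoxy-2-oxo-1-(prop-2-yn-1-yl)cyclohex-3-ene-1-carboxylate
Product: 6 tert-butyl (1R)-4-oxo-1-(prop-2-yn-1-yl)cyclohex-2-ene-1-carboxylate, via allylic alcohol 5 (not isolated)
Conditions: iBu2AlH (1.2 equiv), CH2Cl2, −78 °C; then 1 M HCl, THF, 0 °C → rt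
Reagents that add atoms: water, O
Why: Stork–Danheiser transposition: 1,2-reduction of the vinylogous ester carbonyl, then acid-promoted loss of water and hydrolysis of the enol ether put the carbonyl at C12 and the alkene at C9=C11; the hindered tert-butyl ester is untouched at −78 °C and the quaternary centre cannot epimerise.

Step 4
Reactants: 6 tert-butyl (1R)-4-oxo-1-(prop-2-yn-1-yl)cyclohex-2-ene-1-carboxylate
Product: 7 tert-butyl (1R)-1-(prop-2-yn-1-yl)-4-{[tri(propan-2-yl)silyl]oxy}cyclohexa-2,4-diene-1-carboxylate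
Conditions: iPr3SiOTf, Et3N, CH2Cl2, 0 °C
Reagents that add atoms: tri(propan-2-yl)silyl trifluoromethanesulfonate, CC(C)[Si](C(C)C)(C(C)C)OS(=O)(=O)C(F)(F)F
Why: Soft enolisation at the only enolisable carbon (C13; C8 is quaternary) gives the cross-conjugated 2-silyloxy diene that serves as the carbon nucleophile.

Step 5
Reactants: 7 tert-butyl (1R)-1-(prop-2-yn-1-yl)-4-{[tri(propan-2-yl)silyl]oxy}cyclohexa-2,4-diene-1-carboxylate
Product: 8 tert-butyl (1R,5R)-6-methylidene-4-oxobicyclo[3.2.1]oct-2-ene-1-carboxylate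
Conditions: Ph3PAuCl (2 mol%), AgBF4 (2 mol%), toluene/MeOH 10:1, rt
Reagents that add atoms: none
Why: Monovalent gold-catalysed 5-exo-dig carbocyclisation of a silyl enol ether onto a terminal alkyne (Conia-ene type); C13 can only attack on the face that carries the propargyl arm, so its configuration follows from C8, and protodeauration leaves the C16=C17 methylene.

Step 6
Reactants: 9 propane-1,3-diol
Product: 10 3-{[tert-butyl(diphenyl)silyl]oxy}propan-1-ol
Conditions: NaH (1.0 equiv), THF, 0 °C; tBuPh2SiCl (1.0 equiv), rt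
Reagents that add atoms: tert-butyl(chloro)diphenylsilane, CC(C)(C)[Si](Cl)(c1ccccc1)c1ccccc1
Why: Monosilylation of a symmetrical diol through its sparingly soluble monosodium alkoxide, which reacts once.

Step 7
Reactants: 10 3-{[tert-butyl(diphenyl)silyl]oxy}propan-1-ol
Product: 11 3-{[tert-butyl(diphenyl)silyl]oxy}propanoic acid
Conditions: TEMPO (10 mol%), PhI(OAc)2 (2.2 equiv), MeCN/H2O 1:1, rt
Reagents that add atoms: water, O
Why: Nitroxyl-catalysed oxidation of the primary alcohol through the aldehyde hydrate to the acid; the silyl ether is stable under these near-neutral conditions.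

Step 8
Reactants: 12 (4S)-2,2-dimethyl-1,3-dioxolane-4-carbaldehyde; 13 ethyl 2-(triphenyl-λ5-phosphanylidene)propanoate
Product: 14 ethyl (2E)-3-[(4R)-2,2-dimethyl-1,3-dioxolan-4-yl]-2-methylprop-2-enoate
Conditions: CH2Cl2, 0 °C → rt
Reagents that add atoms: none
Why: Wittig olefination with a stabilised α-branched ylide gives the (E)-trisubstituted enoate (ester trans to the dioxolane); the α-alkoxy aldehyde is used cold to avoid epimerisation.

Step 9
Reactants: 14 ethyl (2E)-3-[(4R)-2,2-dimethyl-1,3-dioxolan-4-yl]-2-methylprop-2-enoate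
Product: 15 ethyl (2E,4R)-4,5-dihydroxy-2-methylpent-2-enoate
Conditions: AcOH/H2O 4:1, 40 °C
Reagents that add atoms: none
Why: Acid hydrolysis of the acetonide; the (E) geometry prevents the freed hydroxyls from lactonising onto the ester.

Step 10
Reactants: 15 ethyl (2E,4R)-4,5-dihydroxy-2-methylpent-2-enoate
Product: 17 ethyl (2E,4R)-4-hydroxy-5-[(4-methoxyphenyl)methoxy]-2-methylpent-2-enoate, via stannylene acetal 16 (not isolated)
Conditions: Bu2SnO, toluene, reflux (Dean–Stark); then 4-MeOC6H4CH2Cl, Bu4NI, 80 °C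
Reagents that add atoms: 4-methoxybenzyl chloride, COc1ccc(CCl)cc1
Why: Stannylene acetal activation of the 1,2-diol directs alkylation to the primary oxygen and leaves the secondary carbinol free.

Step 11
Reactants: 17 ethyl (2E,4R)-4-hydroxy-5-[(4-methoxyphenyl)methoxy]-2-methylpent-2-enoate
Product: 18 (2E,4R)-5-[(4-methoxyphenyl)methoxy]-2-methylpent-2-ene-1,4-diol
Conditions: iBu2AlH (3.5 equiv), CH2Cl2, −78 → −20 °C; aq. KNaC4H4O6
Reagents that add atoms: none
Why: 1,2-Reduction of the enoate to the allylic alcohol; no stereocentre is touched.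

Step 12
Reactants: 18 (2E,4R)-5-[(4-methoxyphenyl)methoxy]-2-methylpent-2-ene-1,4-diol
Product: 19 (2R,3E)-5-{[tert-butyl(dimethyl)silyl]oxy}-1-[(4-methoxyphenyl)methoxy]-4-methylpent-3-en-2-ol
Conditions: tBuMe2SiCl (1.05 equiv), imidazole, CH2Cl2, −20 °C
Reagents that add atoms: tert-butyl(chloro)dimethylsilane, CC(C)(C)[Si](C)(C)Cl
Why: The primary allylic hydroxyl is silylated much faster than the secondary one at low temperature, which leaves the carbinol free for acylation.

Step 13
Reactants: 19 (2R,3E)-5-{[tert-butyl(dimethyl)silyl]oxy}-1-[(4-methoxyphenyl)methoxy]-4-methylpent-3-en-2-ol; 11 3-{[tert-butyl(diphenyl)silyl]oxy}propanoic acid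
Product: 20 (2R,3E)-5-{[tert-butyl(dimethyl)silyl]oxy}-1-[(4-methoxyphenyl)methoxy]-4-methylpent-3-en-2-yl 3-{[tert-butyl(diphenyl)silyl]oxy}propanoate
Conditions: DCC, DMAP (10 mol%), CH2Cl2, 0 °C → rt
Reagents that add atoms: none
Why: Steglich esterification of the secondary allylic alcohol; no stereocentre is involved.

Step 14
Reactants: 20 (2R,3E)-5-{[tert-butyl(dimethyl)silyl]oxy}-1-[(4-methoxyphenyl)methoxy]-4-methylpent-3-en-2-yl 3-{[tert-butyl(diphenyl)silyl]oxy}propanoate
Product: 23 (2S,3R,4E)-2-({[tert-butyl(diphenyl)silyl]oxy}methyl)-3-({[tert-butyl(dimethyl)silyl]oxy}methyl)-6-[(4-methoxyphenyl)methoxy]-3-methylhex-4-enoic acid, via silyl ketene acetal 21 (not isolated), via trimethylsilyl ester 22 (not isolated)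
Conditions: LiN(iPr)2 (1.3 equiv), Me3SiCl/Et3N, THF, −78 °C → 50 °C; aq. NH4Cl
Reagents that add atoms: none
Why: Ireland–Claisen rearrangement: kinetic enolisation in THF gives the ketene acetal with the CH2OSi arm cis to the allylic oxygen, and the chair transition state with the CH2OPMB group of the (R)-carbinol equatorial transfers chirality to quaternary C4 (R) and to C5 while forming the C4–C5 bond and the (E)-C2=C3 alkene; silylation in situ at −78 °C forestalls β-elimination of the silyloxy group.

Step 15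
Reactants: 23 (2S,3R,4E)-2-({[tert-butyl(diphenyl)silyl]oxy}methyl)-3-({[tert-butyl(dimethyl)silyl]oxy}methyl)-6-[(4-methoxyphenyl)methoxy]-3-methylhex-4-enoic acid
Product: 25 (3S,4R,5E)-3-({[tert-butyl(diphenyl)silyl]oxy}methyl)-4-({[tert-butyl(dimethyl)silyl]oxy}methyl)-1-diazo-7-[(4-methoxyphenyl)methoxy]-4-methylhept-5-en-2-one, via acid chloride 24 (not isolated)
Conditions: Me2C=C(Cl)NMe2, CH2Cl2, 0 °C; then CH2N2 (excess), Et2O, 0 °C
Reagents that add atoms: diazomethane, C=[N+]=[N-]
Why: First half of an Arndt–Eistert homologation: the neutral chloroenamine forms the acid chloride without free HCl, and excess diazomethane acylates and scavenges HCl, so C5 (α to the carbonyl) is not epimerised.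

Step 16
Reactants: 25 (3S,4R,5E)-3-({[tert-butyl(diphenyl)silyl]oxy}methyl)-4-({[tert-butyl(dimethyl)silyl]oxy}methyl)-1-diazo-7-[(4-methoxyphenyl)methoxy]-4-methylhept-5-en-2-one
Product: 26 methyl (3S,4R,5E)-3-({[tert-butyl(diphenyl)silyl]oxy}methyl)-4-({[tert-butyl(dimethyl)silyl]oxy}methyl)-7-[(4-methoxyphenyl)methoxy]-4-methylhept-5-enoate
Conditions: PhCO2Ag (10 mol%), Et3N, MeOH, rt, dark
Reagents that add atoms: methanol, CO
Why: Silver-catalysed Wolff rearrangement: C5 migrates with retention and methanol traps the ketene, which places C10 between C5 and the ester carbon C20.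

Step 17
Reactants: 26 methyl (3S,4R,5E)-3-({[tert-butyl(diphenyl)silyl]oxy}methyl)-4-({[tert-butyl(dimethyl)silyl]oxy}methyl)-7-[(4-methoxyphenyl)methoxy]-4-methylhept-5-enoate
Product: 27 methyl (3S,4R)-3-({[tert-butyl(diphenyl)silyl]oxy}methyl)-4-({[tert-butyl(dimethyl)silyl]oxy}methyl)-7-[(4-methoxyphenyl)methoxy]-4-methylheptanoate
Conditions: H2 (1 atm), [Ir(cod)(PCy3)(py)]PF6 (5 mol%), CH2Cl2, rt
Reagents that add atoms: none
Why: Homogeneous hydrogenation of the hindered disubstituted alkene with a cationic iridium catalyst, which does not hydrogenolyse the allylic or benzylic C–O bonds.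

Step 18
Reactants: 27 methyl (3S,4R)-3-({[tert-butyl(diphenyl)silyl]oxy}methyl)-4-({[tert-butyl(dimethyl)silyl]oxy}methyl)-7-[(4-methoxyphenyl)methoxy]-4-methylheptanoate; 8 tert-butyl (1R,5R)-6-methylidene-4-oxobicyclo[3.2.1]oct-2-ene-1-carboxylate
Product: 30 C12 ketone adduct (tert-butyl 6-methylidene-4-oxobicyclo[3.2.1]octane-1-carboxylate carrying the chain on C9 through C10; C10 epimers), via ketene acetal 28 (not isolated), via silyl enol ether 29 (not isolated)
Conditions: 27, LiN(iPr)2, Me3SiCl, THF, −78 °C; then 8 (1.2 equiv), Tf2NH (5 mol%), CH2Cl2, −78 → −40 °C; K2CO3, MeOH, 0 °C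
Reagents that add atoms: none
Why: Mukaiyama–Michael addition: the silylium species formed from Tf2NH and 28 activates the enone, and the ketene acetal attacks C9 along the axial trajectory on the face opposite the C15–C16 bridge, which sets C9 as in the target; C10 forms as a mixture that is erased in step 20.

Step 19
Reactants: 30 C12 ketone adduct
Product: 32 deoxygenated diester (C12 now CH2; C10 epimers), via tosylhydrazone 31 (not isolated)
Conditions: TsNHNH2, EtOH, 50 °C; then catecholborane, CHCl3, 0 °C; NaOAc·3H2O, 60 °C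
Reagents that add atoms: none
Why: Reductive deoxygenation through the tosylhydrazone: hydride adds to C=N and the resulting diazene loses nitrogen, which turns C12 into CH2 under conditions that spare both esters, the silyl ethers and the exocyclic alkene (catecholborane does not hydroborate at this temperature).

Step 20
Reactants: 32 deoxygenated diester
Product: 33 C10 bromo ester with C1 4-methoxybenzyl ether (both C10 epimers)
Conditions: LiN(iPr)2 (1.5 equiv), THF/DMPU, −78 → −40 °C; NBS, −78 °C; aq. NH4Cl
Reagents that add atoms: N-bromosuccinimide, O=C1CCC(=O)N1Br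
Why: Enolate bromination: C10–H is the only enolisable hydrogen (the tert-butyl ester has no α-hydrogen and C12 is no longer a ketone), so excess amide base can be used to overcome the hindered deprotonation; both bromide epimers are useful.

Step 21
Reactants: 33 C10 bromo ester with C1 4-methoxybenzyl ether
Product: 34 C10 bromo ester C1 alcohol
Conditions: DDQ (1.3 equiv), CH2Cl2/pH 7 buffer 10:1, 0 °C
Reagents that add atoms: none
Why: Oxidative cleavage of the 4-methoxybenzyl ether under buffered conditions leaves the tertiary bromide, both silyl ethers and the alkene intact.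

Step 22
Reactants: 34 C10 bromo ester C1 alcohol
Product: 35 bicyclic bromo ester aldehyde (C10 bromide epimers)
Conditions: Dess–Martin periodinane, NaHCO3, CH2Cl2, 0 °C → rt
Reagents that add atoms: none
Why: Buffered hypervalent-iodine oxidation of the primary alcohol to the aldehyde without over-oxidation; the aldehyde is used at once.

Step 23
Reactants: 35 bicyclic bromo ester aldehyde
Product: 36 ring A β-hydroxy ester on the bicyclic core (C20 methyl ester axial on C10, C1–OH equatorial)
Conditions: SmI2 (2.5 equiv, 0.1 M in THF), THF, −78 °C, slow addition of 35 (final 0.01 M); aq. NH4Cl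
Reagents that add atoms: none
Why: Samarium diiodide transfers two electrons to the tertiary C–Br bond and gives a trivalent samarium ester enolate, which adds to the C1 aldehyde in the same molecule; this is an intramolecular samarium Reformatsky (aldol-type) reaction, a known way to six-membered β-hydroxy esters with quaternary α-carbons. Ring A closes by a 6-(enolexo)-exo-trig addition that forms the C1–C10 bond. C10 is set by a chair-like transition state in which the CH2OSi arm on C5 is equatorial, the C19 arm on C4 is therefore axial, and the bicyclic C9 substituent takes the pseudo-equatorial site, because the alternative would place it 1,3-diaxial to C19; the ester carbon C20 thus becomes axial. C1 is set by chelation: the oxophilic trivalent samarium bridges the enolate oxygen and the aldehyde oxygen in a six-membered array, which holds the C1 oxygen equatorial and gauche to C20. The step needs reduction of the α-bromo ester before the aldehyde, which the much faster electron transfer to the activated C–Br bond at −78 °C without HMPA secures. Both C10 bromide epimers give the same enolate, so the mixture converges. The tert-butyl ester has no α-hydrogen and the 1,1-disubstituted alkene is inert to SmI2. Slow addition at high dilution suppresses intermolecular aldol reaction and proton transfer from C2.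

Step 24
Reactants: 36 ring A β-hydroxy ester
Product: 37 C1 triethylsilyl ether of 36
Conditions: Et3SiOTf, 2,6-lutidine, CH2Cl2, −78 → 0 °C
Reagents that add atoms: triethylsilyl trifluoromethanesulfonate, CC[Si](CC)(CC)OS(=O)(=O)C(F)(F)F
Why: Silyl triflate silylation of the hindered equatorial alcohol blocks O1, so that it can neither undergo retro-aldol cleavage during reduction nor compete with O20 in the later lactonisation.

Step 25
Reactants: 37 C1 triethylsilyl ether
Product: 38 C20 primary alcohol (C7 tert-butyl ester retained)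
Conditions: iBu2AlH (3 equiv), CH2Cl2, −78 → 0 °C; aq. KNaC4H4O6
Reagents that add atoms: none
Why: The methyl ester is reduced while the tert-butyl ester on bridgehead quaternary C8 is inert at low temperature; the silyl-capped β-oxygen excludes retro-aldol opening.

Step 26
Reactants: 38 C20 primary alcohol
Product: 41 7,20-lactone (O1 triethylsilyl, O19 tert-butyldimethylsilyl, O6 tert-butyldiphenylsilyl), via bis(trimethylsilyl) derivative 39 (not isolated), via hydroxy acid 40 (not isolated)
Conditions: Me3SiOTf (4 equiv), 2,6-lutidine (6 equiv), CH2Cl2, 0 °C → rt; then K2CO3, MeOH, 0 °C; then EDC·HCl, DMAP, CH2Cl2, rt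
Reagents that add atoms: none
Why: Silyl triflate with 2,6-lutidine cleaves the tert-butyl ester by loss of isobutene under proton-free conditions, which protects the acid-sensitive exocyclic alkene; after methanolysis of the silyl ester and the O20 silyl ether, carbodiimide activation closes the δ-lactone, favoured by the two flanking quaternary carbons, and only O20 is free to react.

Step 27
Reactants: 41 7,20-lactone
Product: 42 1,19-diol lactone (O6 tert-butyldiphenylsilyl)
Conditions: camphorsulfonic acid (20 mol%), MeOH/CH2Cl2 1:1, 0 °C → rt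
Reagents that add atoms: none
Why: Acid-catalysed methanolysis removes the triethylsilyl ether and the primary tert-butyldimethylsilyl ether, while the far more acid-stable tert-butyldiphenylsilyl ether at C6 stays; the mild acid does not protonate the alkene.

Step 28
Reactants: 42 1,19-diol lactone
Product: 43 1,19-diacetate (O6 tert-butyldiphenylsilyl)
Conditions: Ac2O, DMAP, pyridine, rt
Reagents that add atoms: acetic anhydride, CC(=O)OC(C)=O
Why: DMAP-catalysed acetylation of both free hydroxyls; O6 is still silylated, so no selectivity problem arises.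

Step 29
Reactants: 43 1,19-diacetate
Product: 44 C15 allylic alcohol
Conditions: SeO2 (0.5 equiv), tBuOOH (3 equiv), CH2Cl2, rt
Reagents that add atoms: selenium dioxide, O=[Se]=O; tert-butyl hydroperoxide, CC(C)(C)OO
Why: Allylic oxidation by ene reaction and 2,3-sigmatropic shift can only use the C15 hydrogens, because C13 is a bridgehead, and returns the exocyclic alkene; the C15 configuration is irrelevant.

Step 30
Reactants: 44 C15 allylic alcohol
Product: 45 15-oxo-16-ene (O6 tert-butyldiphenylsilyl)
Conditions: Dess–Martin periodinane, NaHCO3, CH2Cl2, rt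
Reagents that add atoms: none
Why: Neutral oxidation of the allylic alcohol to the α-methylene ketone without isomerising the alkene.

Step 31
Reactants: 45 15-oxo-16-ene
Product: 46 target, (1S,4R,5R,8S,9S,10S,13R)-1,19-diacetoxy-6-hydroxy-15-oxo-6,7-secokaur-16-en-7,20-olide
Conditions: HF·pyridine, pyridine, THF, 0 °C → rt
Reagents that add atoms: none
Why: Fluoride cleavage of the silyl ether under weakly acidic conditions, which suppresses acetyl migration from O19 to O6 and conjugate addition to the enone.

## Compound list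

1 | 3-ethoxycyclohex-2-en-1-one | CCOC1=CC(=O)CCC1 | starting material
2 | tert-butyl 4-ethoxy-2-oxocyclohex-3-ene-1-carboxylate (racemic, configurationally labile) | CCOC1=CC(=O)C(C(=O)OC(C)(C)C)CC1 | intermediate
3 | 3-bromoprop-1-yne | C#CCBr | starting material
4 | tert-butyl (1R)-4-ethoxy-2-oxo-1-(prop-2-yn-1-yl)cyclohex-3-ene-1-carboxylate | C#CC[C@@]1(C(=O)OC(C)(C)C)C(=O)C=C(OCC)CC1 | intermediate
5 | tert-butyl (1R)-4-ethoxy-2-hydroxy-1-(prop-2-yn-1-yl)cyclohex-3-ene-1-carboxylate (both C2 epimers) | C#CC[C@@]1(C(=O)OC(C)(C)C)C(O)C=C(OCC)CC1 | intermediate (not isolated)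
6 | tert-butyl (1R)-4-oxo-1-(prop-2-yn-1-yl)cyclohex-2-ene-1-carboxylate | C#CC[C@@]1(C(=O)OC(C)(C)C)C=CC(=O)CC1 | intermediate
7 | tert-butyl (1R)-1-(prop-2-yn-1-yl)-4-{[tri(propan-2-yl)silyl]oxy}cyclohexa-2,4-diene-1-carboxylate | C#CC[C@@]1(C(=O)OC(C)(C)C)C=CC(O[Si](C(C)C)(C(C)C)C(C)C)=CC1 | intermediate
8 | tert-butyl (1R,5R)-6-methylidene-4-oxobicyclo[3.2.1]oct-2-ene-1-carboxylate | C=C1C[C@]2(C(=O)OC(C)(C)C)C[C@H]1C(=O)C=C2 | intermediate
9 | propane-1,3-diol | OCCCO | starting material
10 | 3-{[tert-butyl(diphenyl)silyl]oxy}propan-1-ol | OCCCO[Si](c1ccccc1)(c1ccccc1)C(C)(C)C | intermediate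
11 | 3-{[tert-butyl(diphenyl)silyl]oxy}propanoic acid | OC(=O)CCO[Si](c1ccccc1)(c1ccccc1)C(C)(C)C | intermediate
12 | (4S)-2,2-dimethyl-1,3-dioxolane-4-carbaldehyde | O=C[C@@H]1COC(C)(C)O1 | starting material
13 | ethyl 2-(triphenyl-λ5-phosphanylidene)propanoate | CCOC(=O)C(C)=P(c1ccccc1)(c1ccccc1)c1ccccc1 | starting material
14 | ethyl (2E)-3-[(4R)-2,2-dimethyl-1,3-dioxolan-4-yl]-2-methylprop-2-enoate | CCOC(=O)/C(C)=C/[C@@H]1COC(C)(C)O1 | intermediate
15 | ethyl (2E,4R)-4,5-dihydroxy-2-methylpent-2-enoate | CCOC(=O)/C(C)=C/[C@@H](O)CO | intermediate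
16 | ethyl (2E)-3-[(4R)-2,2-dibutyl-1,3,2-dioxastannolan-4-yl]-2-methylprop-2-enoate | CCOC(=O)/C(C)=C/[C@@H]1CO[Sn](CCCC)(CCCC)O1 | intermediate (not isolated)
17 | ethyl (2E,4R)-4-hydroxy-5-[(4-methoxyphenyl)methoxy]-2-methylpent-2-enoate | CCOC(=O)/C(C)=C/[C@@H](O)COCc1ccc(OC)cc1 | intermediate
18 | (2E,4R)-5-[(4-methoxyphenyl)methoxy]-2-methylpent-2-ene-1,4-diol | OC/C(C)=C/[C@@H](O)COCc1ccc(OC)cc1 | intermediate
19 | (2R,3E)-5-{[tert-butyl(dimethyl)silyl]oxy}-1-[(4-methoxyphenyl)methoxy]-4-methylpent-3-en-2-ol | CC(C)(C)[Si](C)(C)OC/C(C)=C/[C@@H](O)COCc1ccc(OC)cc1 | intermediate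
20 | (2R,3E)-5-{[tert-butyl(dimethyl)silyl]oxy}-1-[(4-methoxyphenyl)methoxy]-4-methylpent-3-en-2-yl 3-{[tert-butyl(diphenyl)silyl]oxy}propanoate | CC(C)(C)[Si](C)(C)OC/C(C)=C/[C@@H](OC(=O)CCO[Si](c1ccccc1)(c1ccccc1)C(C)(C)C)COCc1ccc(OC)cc1 | intermediate
21 | trimethylsilyl ketene acetal of 20 (CH2OSi arm cis to the allylic oxygen) | CC(C)(C)[Si](C)(C)OC/C(C)=C/[C@@H](O/C(O[Si](C)(C)C)=C\CO[Si](c1ccccc1)(c1ccccc1)C(C)(C)C)COCc1ccc(OC)cc1 | intermediate (not isolated)
22 | trimethylsilyl ester of acid 23 | C[Si](C)(C)OC(=O)[C@H](CO[Si](c1ccccc1)(c1ccccc1)C(C)(C)C)[C@](C)(CO[Si](C)(C)C(C)(C)C)/C=C/COCc1ccc(OC)cc1 | intermediate (not isolated)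
23 | (2S,3R,4E)-2-({[tert-butyl(diphenyl)silyl]oxy}methyl)-3-({[tert-butyl(dimethyl)silyl]oxy}methyl)-6-[(4-methoxyphenyl)methoxy]-3-methylhex-4-enoic acid | OC(=O)[C@H](CO[Si](c1ccccc1)(c1ccccc1)C(C)(C)C)[C@](C)(CO[Si](C)(C)C(C)(C)C)/C=C/COCc1ccc(OC)cc1 | intermediate
24 | acid chloride of 23 | ClC(=O)[C@H](CO[Si](c1ccccc1)(c1ccccc1)C(C)(C)C)[C@](C)(CO[Si](C)(C)C(C)(C)C)/C=C/COCc1ccc(OC)cc1 | intermediate (not isolated)
25 | (3S,4R,5E)-3-({[tert-butyl(diphenyl)silyl]oxy}methyl)-4-({[tert-butyl(dimethyl)silyl]oxy}methyl)-1-diazo-7-[(4-methoxyphenyl)methoxy]-4-methylhept-5-en-2-one | [N-]=[N+]=CC(=O)[C@H](CO[Si](c1ccccc1)(c1ccccc1)C(C)(C)C)[C@](C)(CO[Si](C)(C)C(C)(C)C)/C=C/COCc1ccc(OC)cc1 | intermediate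
26 | methyl (3S,4R,5E)-3-({[tert-butyl(diphenyl)silyl]oxy}methyl)-4-({[tert-butyl(dimethyl)silyl]oxy}methyl)-7-[(4-methoxyphenyl)methoxy]-4-methylhept-5-enoate | COC(=O)C[C@H](CO[Si](c1ccccc1)(c1ccccc1)C(C)(C)C)[C@](C)(CO[Si](C)(C)C(C)(C)C)/C=C/COCc1ccc(OC)cc1 | intermediate
27 | methyl (3S,4R)-3-({[tert-butyl(diphenyl)silyl]oxy}methyl)-4-({[tert-butyl(dimethyl)silyl]oxy}methyl)-7-[(4-methoxyphenyl)methoxy]-4-methylheptanoate | COC(=O)C[C@H](CO[Si](c1ccccc1)(c1ccccc1)C(C)(C)C)[C@](C)(CO[Si](C)(C)C(C)(C)C)CCCOCc1ccc(OC)cc1 | intermediate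
28 | trimethylsilyl ketene acetal of 27 (C10=C20, both alkene geometries) | COC(O[Si](C)(C)C)=C[C@H](CO[Si](c1ccccc1)(c1ccccc1)C(C)(C)C)[C@](C)(CO[Si](C)(C)C(C)(C)C)CCCOCc1ccc(OC)cc1 | intermediate (not isolated)
29 | C11=C12 trimethylsilyl enol ether of ketone 30 | C=C1C[C@]2(C(=O)OC(C)(C)C)C[C@H]1C(O[Si](C)(C)C)=C[C@H]2C(C(=O)OC)[C@H](CO[Si](c1ccccc1)(c1ccccc1)C(C)(C)C)[C@](C)(CO[Si](C)(C)C(C)(C)C)CCCOCc1ccc(OC)cc1 | intermediate (not isolated)
30 | tert-butyl 6-methylidene-4-oxobicyclo[3.2.1]octane-1-carboxylate (C8, C9, C13 configured as in 46) carrying on C9 the chain C10H(CO2Me)–C5H(CH2OSitBuPh2)–C4(CH3)(CH2OSitBuMe2)–(CH2)3–O–CH2C6H4OMe, C4 (R), C5 (S), C10 epimers | C=C1C[C@]2(C(=O)OC(C)(C)C)C[C@H]1C(=O)C[C@H]2C(C(=O)OC)[C@H](CO[Si](c1ccccc1)(c1ccccc1)C(C)(C)C)[C@](C)(CO[Si](C)(C)C(C)(C)C)CCCOCc1ccc(OC)cc1 | intermediate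
31 | C12 4-methylbenzenesulfonylhydrazone of 30 | C=C1C[C@]2(C(=O)OC(C)(C)C)C[C@H]1C(=NNS(=O)(=O)c1ccc(C)cc1)C[C@H]2C(C(=O)OC)[C@H](CO[Si](c1ccccc1)(c1ccccc1)C(C)(C)C)[C@](C)(CO[Si](C)(C)C(C)(C)C)CCCOCc1ccc(OC)cc1 | intermediate (not isolated)
32 | as 30 with C12 as CH2 (tert-butyl 6-methylidenebicyclo[3.2.1]octane-1-carboxylate with the same chain on C9; C10 epimers) | C=C1C[C@]2(C(=O)OC(C)(C)C)C[C@H]1CC[C@H]2C(C(=O)OC)[C@H](CO[Si](c1ccccc1)(c1ccccc1)C(C)(C)C)[C@](C)(CO[Si](C)(C)C(C)(C)C)CCCOCc1ccc(OC)cc1 | intermediate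
33 | as 32 with bromine on C10 (both epimers) | C=C1C[C@]2(C(=O)OC(C)(C)C)C[C@H]1CC[C@H]2C(Br)(C(=O)OC)[C@H](CO[Si](c1ccccc1)(c1ccccc1)C(C)(C)C)[C@](C)(CO[Si](C)(C)C(C)(C)C)CCCOCc1ccc(OC)cc1 | intermediate
34 | as 33 with free C1 hydroxyl | C=C1C[C@]2(C(=O)OC(C)(C)C)C[C@H]1CC[C@H]2C(Br)(C(=O)OC)[C@H](CO[Si](c1ccccc1)(c1ccccc1)C(C)(C)C)[C@](C)(CO[Si](C)(C)C(C)(C)C)CCCO | intermediate
35 | bicyclic bromo ester aldehyde: as 34 with C1 as aldehyde | C=C1C[C@]2(C(=O)OC(C)(C)C)C[C@H]1CC[C@H]2C(Br)(C(=O)OC)[C@H](CO[Si](c1ccccc1)(c1ccccc1)C(C)(C)C)[C@](C)(CO[Si](C)(C)C(C)(C)C)CCC=O | intermediate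
36 | ring A β-hydroxy ester: tert-butyl 6-methylidenebicyclo[3.2.1]octane-1-carboxylate carrying on C9 the cyclohexane ring A, with axial CO2Me (C20) on C10, equatorial 1-OH, axial CH2OSitBuMe2 (C19) and CH3 on C4, equatorial CH2OSitBuPh2 (C6) on C5; all stereocentres as in 46 | C=C1C[C@]2(C(=O)OC(C)(C)C)C[C@H]1CC[C@H]2[C@]1(C(=O)OC)[C@@H](O)CC[C@@](C)(CO[Si](C)(C)C(C)(C)C)[C@H]1CO[Si](c1ccccc1)(c1ccccc1)C(C)(C)C | intermediate
37 | 1-O-triethylsilyl ether of 36 | C=C1C[C@]2(C(=O)OC(C)(C)C)C[C@H]1CC[C@H]2[C@]1(C(=O)OC)[C@@H](O[Si](CC)(CC)CC)CC[C@@](C)(CO[Si](C)(C)C(C)(C)C)[C@H]1CO[Si](c1ccccc1)(c1ccccc1)C(C)(C)C | intermediate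
38 | as 37 with C20 as CH2OH | C=C1C[C@]2(C(=O)OC(C)(C)C)C[C@H]1CC[C@H]2[C@]1(CO)[C@@H](O[Si](CC)(CC)CC)CC[C@@](C)(CO[Si](C)(C)C(C)(C)C)[C@H]1CO[Si](c1ccccc1)(c1ccccc1)C(C)(C)C | intermediate
39 | as 38 with C7 trimethylsilyl ester and O20 trimethylsilyl ether | C=C1C[C@]2(C(=O)O[Si](C)(C)C)C[C@H]1CC[C@H]2[C@]1(CO[Si](C)(C)C)[C@@H](O[Si](CC)(CC)CC)CC[C@@](C)(CO[Si](C)(C)C(C)(C)C)[C@H]1CO[Si](c1ccccc1)(c1ccccc1)C(C)(C)C | intermediate (not isolated)
40 | as 38 with C7 as free carboxylic acid | C=C1C[C@]2(C(=O)O)C[C@H]1CC[C@H]2[C@]1(CO)[C@@H](O[Si](CC)(CC)CC)CC[C@@](C)(CO[Si](C)(C)C(C)(C)C)[C@H]1CO[Si](c1ccccc1)(c1ccccc1)C(C)(C)C | intermediate (not isolated)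
41 | 6,7-secokaur-16-en-7,20-olide with 1-OSiEt3, 19-OSitBuMe2, 6-OSitBuPh2; stereocentres as in 46 | C=C1C[C@]23C[C@H]1CC[C@H]2[C@]1(COC3=O)[C@@H](O[Si](CC)(CC)CC)CC[C@@](C)(CO[Si](C)(C)C(C)(C)C)[C@H]1CO[Si](c1ccccc1)(c1ccccc1)C(C)(C)C | intermediate
42 | as 41 with free 1-OH and 19-OH | C=C1C[C@]23C[C@H]1CC[C@H]2[C@]1(COC3=O)[C@@H](O)CC[C@@](C)(CO)[C@H]1CO[Si](c1ccccc1)(c1ccccc1)C(C)(C)C | intermediate
43 | 1,19-diacetate of 42 | C=C1C[C@]23C[C@H]1CC[C@H]2[C@]1(COC3=O)[C@@H](OC(C)=O)CC[C@@](C)(COC(C)=O)[C@H]1CO[Si](c1ccccc1)(c1ccccc1)C(C)(C)C | intermediate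
44 | 15-hydroxy derivative of 43 (either C15 epimer) | C=C1C(O)[C@]23C[C@H]1CC[C@H]2[C@]1(COC3=O)[C@@H](OC(C)=O)CC[C@@](C)(COC(C)=O)[C@H]1CO[Si](c1ccccc1)(c1ccccc1)C(C)(C)C | intermediate
45 | 6-O-tert-butyldiphenylsilyl ether of 46 | C=C1C(=O)[C@]23C[C@H]1CC[C@H]2[C@]1(COC3=O)[C@@H](OC(C)=O)CC[C@@](C)(COC(C)=O)[C@H]1CO[Si](c1ccccc1)(c1ccccc1)C(C)(C)C | intermediate
46 | (1S,4R,5R,8S,9S,10S,13R)-1,19-diacetoxy-6-hydroxy-15-oxo-6,7-secokaur-16-en-7,20-olide (kaurane numbering) | C=C1C(=O)[C@]23C[C@H]1CC[C@H]2[C@]1(COC3=O)[C@@H](OC(C)=O)CC[C@@](C)(COC(C)=O)[C@H]1CO | target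

## Step count and risk

Total: 31 steps. Longest linear sequence: 24 steps (12 to 46: steps 8–31). The bicyclic enone 8 (steps 1–5) and acid 11 (steps 6–7) are made in side branches.

**Step 23 (key step).** The most likely failures are proton quench of the samarium enolate (simple debromination, because closure onto a neopentyl-like centre is slow) and closure through a transition state that places the C9 group axial, giving the wrong C10 face, because the acyclic enolate is free to rotate about C5–C10. The fallback ties O6 to C20 so that the enolate is part of a five-membered ring and only cis fusion is feasible. It sets out from 32: Bu4NF removes both silyl ethers and the O6 alkoxide closes onto the methyl ester to give the γ-lactone alcohol F14. tBuMe2SiCl with imidazole gives the 19-silyl ether F15. LiN(SiMe3)2 then NBS gives the bromolactone F16. DDQ gives the alcohol F17 and Dess–Martin periodinane the aldehyde F18. SmI2 at −78 °C closes ring A to the cis-fused hydroxy lactone F19. Et3SiOTf with 2,6-lutidine gives the silyl ether F20. LiBH4 opens the lactone to the 6,20-diol F21. tBuPh2SiCl with imidazole at −20 °C silylates the less hindered O6, and the fallback rejoins the route at 38.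

**Step 18.** The likely failure is that no C–C bond forms (silyl transfer only, or recovery of 8), because C9 is flanked by quaternary C8 and the nucleophilic C10 by the branched C5. The fallback uses a smaller cyclic donor. It sets out from 27: Bu4NF gives the hydroxy γ-lactone F9. tBuMe2SiCl with imidazole gives the silyl ether F10. LiN(iPr)2 and Me3SiCl give the cyclic ketene acetal F11. Addition to 8 with Tf2NH (5 mol%), followed by K2CO3 in MeOH, gives the lactone ketone F12, with attack trans to the C5 substituent and on the same face of C9 as before. LiOH, then tBuPh2SiCl with imidazole, then K2CO3 in aqueous MeOH give the silyloxy acid F13. Me3SiCHN2 in MeOH esterifies it, and the fallback rejoins the route at 30.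

**Step 14.** The likely failures are erosion of the C5 configuration through a mixed ketene acetal geometry and loss of silanolate from the ester enolate before silylation. The fallback separates the two stereocentres. It sets out from 19: triethyl orthoacetate with catalytic propionic acid at 140 °C (Johnson–Claisen, no enolate, same chair) gives the ethyl ester F4 with C4 set. LiOH gives the acid F5. Pivaloyl chloride with Et3N, then lithiated (4S)-4-benzyl-1,3-oxazolidin-2-one, gives the imide F6. NaN(SiMe3)2 and methyl bromoacetate give the alkylated imide F7, with C5 set by the auxiliary. LiBH4 with one equivalent of water removes the auxiliary reductively to give the hydroxy ester F8. tBuPh2SiCl with imidazole silylates O6, and the fallback rejoins the route at 26.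

**Step 2.** The likely failure is insufficient face discrimination in the ion pair, because the enolate of 2 is a cross-conjugated vinylogous ester and not the simple saturated β-keto ester for which such catalysts are best documented. The fallback uses transition-metal catalysis and a different ring closure. It sets out from 2: allyl acetate with [Pd(C3H5)Cl]2, the (S,S)-1,2-diaminocyclohexane-derived bis(2-diphenylphosphinobenzamide) ligand (or its antipode) and tetramethylguanidine in toluene gives the allyl β-keto ester F1 by asymmetric allylic alkylation. iBu2AlH then 1 M HCl gives the allyl cyclohexenone F2. tBuMe2SiOTf with Et3N gives the silyl dienol ether F3. Pd(OAc)2 (10 mol%) under O2 in DMSO at 45 °C (cycloalkenylation by divalent palladium, with β-hydride elimination to the exocyclic alkene) closes ring D, and the fallback rejoins the route at 8.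

## Further compounds

F1 | step 2 | tert-butyl (1R)-4-ethoxy-2-oxo-1-(prop-2-en-1-yl)cyclohex-3-ene-1-carboxylate | C=CC[C@@]1(C(=O)OC(C)(C)C)C(=O)C=C(OCC)CC1
F2 | step 2 | tert-butyl (1R)-4-oxo-1-(prop-2-en-1-yl)cyclohex-2-ene-1-carboxylate | C=CC[C@@]1(C(=O)OC(C)(C)C)C=CC(=O)CC1
F3 | step 2 | tert-butyl (1S)-4-{[tert-butyl(dimethyl)silyl]oxy}-1-(prop-2-en-1-yl)cyclohexa-2,4-diene-1-carboxylate | C=CC[C@@]1(C(=O)OC(C)(C)C)C=CC(O[Si](C)(C)C(C)(C)C)=CC1
F4 | step 14 | ethyl (3S,4E)-3-({[tert-butyl(dimethyl)silyl]oxy}methyl)-6-[(4-methoxyphenyl)methoxy]-3-methylhex-4-enoate | CCOC(=O)C[C@](C)(CO[Si](C)(C)C(C)(C)C)/C=C/COCc1ccc(OC)cc1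
F5 | step 14 | (3S,4E)-3-({[tert-butyl(dimethyl)silyl]oxy}methyl)-6-[(4-methoxyphenyl)methoxy]-3-methylhex-4-enoic acid | OC(=O)C[C@](C)(CO[Si](C)(C)C(C)(C)C)/C=C/COCc1ccc(OC)cc1
F6 | step 14 | (4S)-4-benzyl-3-acyl-1,3-oxazolidin-2-one of acid F5 | O=C1OC[C@H](Cc2ccccc2)N1C(=O)C[C@](C)(CO[Si](C)(C)C(C)(C)C)/C=C/COCc1ccc(OC)cc1
F7 | step 14 | imide F6 alkylated at C5 with CH2CO2Me (C5 configured as in 26) | O=C1OC[C@H](Cc2ccccc2)N1C(=O)[C@@H](CC(=O)OC)[C@](C)(CO[Si](C)(C)C(C)(C)C)/C=C/COCc1ccc(OC)cc1
F8 | step 14 | methyl (5E)-4-({[tert-butyl(dimethyl)silyl]oxy}methyl)-3-(hydroxymethyl)-7-[(4-methoxyphenyl)methoxy]-4-methylhept-5-enoate, C3 and C4 as in 26 | COC(=O)C[C@H](CO)[C@](C)(CO[Si](C)(C)C(C)(C)C)/C=C/COCc1ccc(OC)cc1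
F9 | step 18 | 4-substituted oxolan-2-one (C20(=O)–O–C6 lactone) with C4 carrying CH3, CH2OH and (CH2)3OCH2C6H4OMe; C4 and C5 as in 27 | O=C1C[C@@H]([C@](C)(CO)CCCOCc2ccc(OC)cc2)CO1
F10 | step 18 | 19-O-tert-butyldimethylsilyl ether of F9 | O=C1C[C@@H]([C@](C)(CO[Si](C)(C)C(C)(C)C)CCCOCc2ccc(OC)cc2)CO1
F11 | step 18 | 2-(trimethylsilyloxy)-4,5-dihydrofuran derived from F10 | C[Si](C)(C)OC1=C[C@@H]([C@](C)(CO[Si](C)(C)C(C)(C)C)CCCOCc2ccc(OC)cc2)CO1
F12 | step 18 | Michael adduct of F11 and 8: C12 ketone with the γ-lactone on C9 through C10 | C=C1C[C@]2(C(=O)OC(C)(C)C)C[C@H]1C(=O)C[C@H]2C1C(=O)OC[C@@H]1[C@](C)(CO[Si](C)(C)C(C)(C)C)CCCOCc1ccc(OC)cc1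
F13 | step 18 | C20 carboxylic acid corresponding to 30 | C=C1C[C@]2(C(=O)OC(C)(C)C)C[C@H]1C(=O)C[C@H]2C(C(=O)O)[C@H](CO[Si](c1ccccc1)(c1ccccc1)C(C)(C)C)[C@](C)(CO[Si](C)(C)C(C)(C)C)CCCOCc1ccc(OC)cc1
F14 | step 23 | C20(=O)–O–C6 γ-lactone from 32 with free 19-OH | C=C1C[C@]2(C(=O)OC(C)(C)C)C[C@H]1CC[C@H]2C1C(=O)OC[C@@H]1[C@](C)(CO)CCCOCc1ccc(OC)cc1
F15 | step 23 | 19-O-tert-butyldimethylsilyl ether of F14 | C=C1C[C@]2(C(=O)OC(C)(C)C)C[C@H]1CC[C@H]2C1C(=O)OC[C@@H]1[C@](C)(CO[Si](C)(C)C(C)(C)C)CCCOCc1ccc(OC)cc1
F16 | step 23 | C10 bromolactone from F15 | C=C1C[C@]2(C(=O)OC(C)(C)C)C[C@H]1CC[C@H]2C1(Br)C(=O)OC[C@@H]1[C@](C)(CO[Si](C)(C)C(C)(C)C)CCCOCc1ccc(OC)cc1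
F17 | step 23 | bromolactone C1 alcohol | C=C1C[C@]2(C(=O)OC(C)(C)C)C[C@H]1CC[C@H]2C1(Br)C(=O)OC[C@@H]1[C@](C)(CO[Si](C)(C)C(C)(C)C)CCCO
F18 | step 23 | bromolactone C1 aldehyde | C=C1C[C@]2(C(=O)OC(C)(C)C)C[C@H]1CC[C@H]2C1(Br)C(=O)OC[C@@H]1[C@](C)(CO[Si](C)(C)C(C)(C)C)CCC=O
F19 | step 23 | ring A 1-hydroxy compound with cis-fused C20(=O)–O–C6 γ-lactone | C=C1C[C@]2(C(=O)OC(C)(C)C)C[C@H]1CC[C@H]2[C@]13C(=O)OC[C@@H]3[C@](C)(CO[Si](C)(C)C(C)(C)C)CC[C@@H]1O
F20 | step 23 | 1-O-triethylsilyl ether of F19 | C=C1C[C@]2(C(=O)OC(C)(C)C)C[C@H]1CC[C@H]2[C@]13C(=O)OC[C@@H]3[C@](C)(CO[Si](C)(C)C(C)(C)C)CC[C@@H]1O[Si](CC)(CC)CC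
F21 | step 23 | 6,20-diol corresponding to 38 without the O6 silyl group | C=C1C[C@]2(C(=O)OC(C)(C)C)C[C@H]1CC[C@H]2[C@]1(CO)[C@@H](O[Si](CC)(CC)CC)CC[C@@](C)(CO[Si](C)(C)C(C)(C)C)[C@H]1CO
A1 | alternative 1 | tetracyclic C15,C16-dione with C12 carbinol, 1,19-diacetate, O6 silyl ether | O=C1C(=O)[C@]23C[C@H]1[C@@H](O)C[C@H]2[C@]1(COC3=O)[C@@H](OC(C)=O)CC[C@@](C)(COC(C)=O)[C@H]1CO[Si](C)(C)C(C)(C)C
A2 | alternative 2 | ring C cyclohexene acid with quaternary C8 and 2-bromoallyl arm | C=C(Br)C[C@]1(C(=O)O)CC=CC[C@H]1[C@]1(CO[Si](CC)(CC)CC)[C@@H](O[Si](C)(C)C(C)(C)C)CC[C@@](C)(CO[Si](C)(C)C(C)(C)C)[C@H]1COCc1ccc(OC)cc1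
A3 | alternative 3 | ring A silyl enol ether with C6–O–C20 γ-lactone and C19 methyl ester on the bicyclic core | C=C1C[C@]2(C(=O)OC(C)(C)C)C[C@H]1CC[C@H]2[C@@]12COC(=O)[C@@H]1[C@](C)(C(=O)OC)CC=C2O[Si](C)(C)C(C)(C)C
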